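The vessel was closed, stirred and held at one temperature, and the runs differed in their charge of starting material.

| setting | dusk | spring | summer | midnight |
|---|---|---|---|---|
| starting material | 0.600 M | 0.300 M | 1.80 M | 0.600 M |
| free catalyst | 0.0300 M | 0.0300 M | 0.0300 M | 0.0300 M |
| time |  |  |  | 400 h |

- dusk run (time / h: [target] / M): 15: 0.036; 46: 0.109; 88: 0.163; 140: 0.190; 200: 0.190
- spring run (time / h: [target] / M): 15: 0.004; 46: 0.036; 88: 0.084; 140: 0.088; 200: 0.088
- summer run (time / h: [target] / M): 15: 0.202; 46: 0.482; 88: 0.598; 140: 0.624; 200: 0.635

(each reading ± 0.009 M)

1. reaction order in [starting material] at the outset, round the charge of the dusk run, defined at two percent of the starting material turned into target (one fixed amount of target, the same in the runs compared)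
2. target in the midnight run at 400 h, as a share of the starting material charged
3. which of these the readings show (a little impurity takes part of the catalyst at once / the product kills the catalyst / nothing beyond the main steps / the loaded catalyst dies / an uncatalysed path runs beside / the substrate is lost by itself)

- Overall: starting material -> target, with free catalyst as catalyst.
- Constant volume, constant temperature.
- Readings of a species count what is bound in complexes too.
- An order is taken over about fifteen percent of the charge, up and down.

Each run climbed and then went flat well short of its charge. I ranked the time scales of the dusk run, taking the mean rate up to the second reading and the last reading as the plateau:

r = 0.109 M / 46 h = 0.00237 M h⁻¹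

τ = c(target, plateau) / r = 80.2 h

This τ, the stop time, is the time the early rate would need to make the plateau. Next came the emptying time, charge over early rate, 253 h, longer than the stop time, so the dusk run went flat with 0.410 M of its charge not turned into target. Slowest was the 400 h of the midnight run, which has the dusk charge, so I expected the dusk plateau there, 31.7% of charge.

Reckoned the same way, the spring run gave 112 h, read loosely given the scatter, and the summer run 60.6 h, shorter than dusk. Comparing at one amount of target, 0.036 M in dusk and 0.036 M in spring, I reckoned an order of 1.62. With a first-order loss of starting material beside a path of that order, the rate of the path over the rate of the loss, at a like share of charge turned, grows with the charge to the power of the order less one, a factor of 3.02 from the spring run to the summer run. The plateau over the rest of the charge rose between those runs by a factor of 1.31, less than that, so I set the loss aside and chose product poisoning: the product kills the catalyst.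

The forecast gave an order of 1.4, 32% and this choice: the substrate is lost by itself. Its ground was: “A parallel first-order loss of substrate gives a nearly constant yield fraction, which fits”. We part on that choice.

The simulation gave an order of 1.7, 34.8% and this choice: the product kills the catalyst.

    free catalyst + starting material ⇌ catalyst-substrate complex, settled at all times (0.1730 M⁻¹)
    catalyst-substrate complex + starting material ⇌ doubly bound catalyst, settled at all times (2.290 M⁻¹)
    doubly bound catalyst → target + catalyst-substrate complex (1.001 h⁻¹)
    free catalyst + target → spent catalyst + target (0.1102 M⁻¹ h⁻¹)

The midnight run ended at 34.8%, which is 0.209 M of target, more than the last dusk reading. The step with 0.110 M⁻¹ h⁻¹ takes free catalyst with target as its partner. Using the rates stored at one fixed amount of target, the stop time for the midnight target over the dusk rate, at the same charge, is 64.7 h. The spring plateau gives 99.4 h, and the summer plateau gives less, 43.7 h.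

All runs are simulated from invented constants, noise included.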